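The target is cut at C8, the carbon that carries the aryl ether oxygen of ring B (the 2,6-dimethoxyphenoxy ring), one hydrogen, the carbinol carbon C7 bound to ring A (the 3,4,5-trimethoxyphenyl ring) and the methyl carbon C9. These are the four ligands a diazoacetate carbene carbon holds after it has captured a phenol oxygen and then an aldehyde carbon. One three-component operation should therefore forge C8–O and C7–C8 and set both stereocentres (syn, 7R,8R). Its precursors are three commercial, achiral compounds: 4-bromo-2,6-dimethoxyphenol, ethyl diazoacetate and 3,4,5-trimethoxybenzaldehyde. The ester carbon later becomes the C9 methyl and the bromide the propenol arm.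

Key step: step 1

Assumption: the enantiomer of the BINOL phosphoric acid that leads to the (2S,3R) ester cannot be derived from known cases for a phenol and an acceptor-only diazoacetate; (R)-TRIP [(R)-3,3'-bis(2,4,6-triisopropylphenyl)-1,1'-binaphthyl-2,2'-diyl hydrogen phosphate] is written, and its commercial antipode is to be used if the facial sense proves opposite.

Step 1
Reactants: 1 4-bromo-2,6-dimethoxyphenol; 2 ethyl diazoacetate; 3 3,4,5-trimethoxybenzaldehyde
Product: 5 ethyl (2S,3R)-2-(4-bromo-2,6-dimethoxyphenoxy)-3-hydroxy-3-(3,4,5-trimethoxyphenyl)propanoate, via oxonium ylide 4 (not isolated)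
Conditions: Rh2(OAc)4 (2 mol %), (R)-TRIP (10 mol %), 4 Å MS, CH2Cl2, 0 °C; 2 (1.5 equiv) added over 3 h by syringe pump to 1 (1 equiv) and 3 (2 equiv)
Reagents that add atoms: none
Why: Proposed new method: Rh2(OAc)4 releases N2 from 2 to give an electrophilic rhodium carbene, the hydroxyl oxygen of 1 adds to it to form oxonium ylide 4 (equivalent to the enol of the aryloxyacetate), and this enol, bound through its O–H to the P=O of the phosphoric acid whose P–OH activates 3, should add to the aldehyde carbon and forge C7–C8 before a 1,2-proton shift completes simple O–H insertion. The closest known reaction type is the three-component aldol- or Mannich-type trapping of oxonium ylides generated from aryl diazoacetates and alcohols under Rh2(OAc)4 with a chiral phosphoric acid or chiral Lewis acid co-catalyst; a phenol as the O–H partner combined with an acceptor-only diazoacetate is the untested part. No ring is closed. Both stereocentres arise in one hydrogen-bonded, acid-bridged transition state: the syn relation between the C8 aryloxy group and the C7 hydroxyl should follow from the enol geometry with aryloxy and enol O–H on the same side meeting the aldehyde, and the absolute 7R,8R sense (2S,3R in the ester) from the 3,3'-aryl walls of the catalyst. The selectivity required is trapping over proton transfer, and the process is set up for it by keeping 3 in excess and 2 at a low stationary concentration at 0 °C over molecular sieves. On the substrate side, the para-methoxy group of 3 is twisted out of conjugation by its two neighbours so that the aldehyde is roughly as electrophilic as benzaldehyde, and the O–H of 1 is hindered and hydrogen-bonded to an ortho-methoxy group, which should slow the unassisted proton shift.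

Step 2
Reactants: 5 ethyl (2S,3R)-2-(4-bromo-2,6-dimethoxyphenoxy)-3-hydroxy-3-(3,4,5-trimethoxyphenyl)propanoate
Product: 6 (1R,2R)-2-(4-bromo-2,6-dimethoxyphenoxy)-1-(3,4,5-trimethoxyphenyl)propane-1,3-diol
Conditions: LiBH4 (2.5 equiv), THF, 0 °C to rt; then H2O
Reagents that add atoms: none
Why: Chemoselective hydride reduction of the ester, assisted by chelation of lithium between the ester carbonyl and the α-aryloxy and β-hydroxy oxygens, should give the 1,3-diol without touching the aryl bromide, and at 0 °C hydride transfer should outpace retro-aldol cleavage so that C7 and C8 keep their configuration.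

Step 3
Reactants: 6 (1R,2R)-2-(4-bromo-2,6-dimethoxyphenoxy)-1-(3,4,5-trimethoxyphenyl)propane-1,3-diol
Product: 7 (2R,3R)-2-(4-bromo-2,6-dimethoxyphenoxy)-3-hydroxy-3-(3,4,5-trimethoxyphenyl)propyl 4-methylbenzenesulfonate
Conditions: TsCl (1.1 equiv), pyridine, CH2Cl2, 0 °C
Reagents that add atoms: 4-toluenesulfonyl chloride (TsCl), Cc1ccc(cc1)S(=O)(=O)Cl
Why: Sulfonylation (tosylation) is sterically governed, so the primary C9 hydroxyl should react with the limiting sulfonyl chloride at 0 °C while the secondary benzylic C7 hydroxyl, shielded by ring A and the neighbouring aryloxy group, stays free and no stereocentre is touched.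

Step 4
Reactants: 7 (2R,3R)-2-(4-bromo-2,6-dimethoxyphenoxy)-3-hydroxy-3-(3,4,5-trimethoxyphenyl)propyl 4-methylbenzenesulfonate
Product: 8 (1R,2R)-2-(4-bromo-2,6-dimethoxyphenoxy)-1-(3,4,5-trimethoxyphenyl)propan-1-ol
Conditions: LiBHEt3 (3 equiv), THF, 0 °C to rt; then H2O
Reagents that add atoms: none
Why: Super-Hydride reduction, an SN2 displacement of the primary sulfonate by the very nucleophilic LiBHEt3, should turn C9 into the methyl group; the first equivalent converts the C7 hydroxyl into a weakly nucleophilic triethylborate-bound alkoxide (which disfavours oxetane closure), the aryl bromide is inert to hydride without a transition metal, and neither stereocentre is involved.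

Step 5
Reactants: 8 (1R,2R)-2-(4-bromo-2,6-dimethoxyphenoxy)-1-(3,4,5-trimethoxyphenyl)propan-1-ol; 9 (E)-3-(tert-butyldimethylsilyloxy)prop-1-enylboronic acid pinacol ester
Product: 10 (1R,2R)-2-{4-[(E)-3-(tert-butyldimethylsilyloxy)prop-1-enyl]-2,6-dimethoxyphenoxy}-1-(3,4,5-trimethoxyphenyl)propan-1-ol
Conditions: Pd(OAc)2 (3 mol %), SPhos (6 mol %), K3PO4 (3 equiv), THF/H2O, 60 °C
Reagents that add atoms: none
Why: Suzuki–Miyaura coupling: the unhindered aryl bromide para to the ether oxygen should undergo oxidative addition to the SPhos-ligated zerovalent palladium formed in situ, and transmetalation and reductive elimination transfer the alkenyl group with retention of its E geometry, while the free benzylic alcohol and the silyl ether tolerate aqueous phosphate.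

Step 6
Reactants: 10 (1R,2R)-2-{4-[(E)-3-(tert-butyldimethylsilyloxy)prop-1-enyl]-2,6-dimethoxyphenoxy}-1-(3,4,5-trimethoxyphenyl)propan-1-ol
Product: 11 (1R,2R)-2-{4-[(E)-3-hydroxyprop-1-enyl]-2,6-dimethoxyphenoxy}-1-(3,4,5-trimethoxyphenyl)propan-1-ol
Conditions: TBAF (1.2 equiv), THF, 0 °C to rt
Reagents that add atoms: none
Why: Fluoride-mediated desilylation, driven by Si–F bond formation, should release the primary allylic alcohol under non-acidic conditions that spare the acid-labile, electron-rich benzylic alcohol at C7, the aryl ether and the E alkene.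

Compound list
1 | 4-bromo-2,6-dimethoxyphenol | COc1cc(Br)cc(OC)c1O | starting material
2 | ethyl diazoacetate | CCOC(=O)C=[N+]=[N-] | starting material
3 | 3,4,5-trimethoxybenzaldehyde | COc1cc(C=O)cc(OC)c1OC | starting material
4 | oxonium ylide from 1 and the carbene of 2: (4-bromo-2,6-dimethoxyphenyl)oxonium 2-ethoxy-2-oxoethylide, reacting as the enol of ethyl 2-(4-bromo-2,6-dimethoxyphenoxy)acetate | CCOC(=O)[CH-][OH+]c1c(OC)cc(Br)cc1OC | intermediate (not isolated)
5 | ethyl (2S,3R)-2-(4-bromo-2,6-dimethoxyphenoxy)-3-hydroxy-3-(3,4,5-trimethoxyphenyl)propanoate | CCOC(=O)[C@@H](Oc1c(OC)cc(Br)cc1OC)[C@H](O)c1cc(OC)c(OC)c(OC)c1 | intermediate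
6 | (1R,2R)-2-(4-bromo-2,6-dimethoxyphenoxy)-1-(3,4,5-trimethoxyphenyl)propane-1,3-diol | OC[C@@H](Oc1c(OC)cc(Br)cc1OC)[C@H](O)c1cc(OC)c(OC)c(OC)c1 | intermediate
7 | (2R,3R)-2-(4-bromo-2,6-dimethoxyphenoxy)-3-hydroxy-3-(3,4,5-trimethoxyphenyl)propyl 4-methylbenzenesulfonate | Cc1ccc(cc1)S(=O)(=O)OC[C@@H](Oc1c(OC)cc(Br)cc1OC)[C@H](O)c1cc(OC)c(OC)c(OC)c1 | intermediate
8 | (1R,2R)-2-(4-bromo-2,6-dimethoxyphenoxy)-1-(3,4,5-trimethoxyphenyl)propan-1-ol | C[C@@H](Oc1c(OC)cc(Br)cc1OC)[C@H](O)c1cc(OC)c(OC)c(OC)c1 | intermediate
9 | (E)-3-(tert-butyldimethylsilyloxy)prop-1-enylboronic acid pinacol ester | CC(C)(C)[Si](C)(C)OC/C=C/B1OC(C)(C)C(C)(C)O1 | starting material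
10 | (1R,2R)-2-{4-[(E)-3-(tert-butyldimethylsilyloxy)prop-1-enyl]-2,6-dimethoxyphenoxy}-1-(3,4,5-trimethoxyphenyl)propan-1-ol | C[C@@H](Oc1c(OC)cc(/C=C/CO[Si](C)(C)C(C)(C)C)cc1OC)[C@H](O)c1cc(OC)c(OC)c(OC)c1 | intermediate
11 | (1R,2R)-2-{4-[(E)-3-hydroxyprop-1-enyl]-2,6-dimethoxyphenoxy}-1-(3,4,5-trimethoxyphenyl)propan-1-ol | COc1cc([C@@H](O)[C@@H](C)Oc2c(OC)cc(/C=C/CO)cc2OC)cc(OC)c1OC | target

Total step count: 6. Longest linear sequence: 6 steps (1, 2 and 3 to 5, then 6, 7, 8, 10, 11); the only other building block, 9, is commercial.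

Steps most likely to fail

Step 1 (proposed new method). The oxonium ylide may collapse by proton transfer to the plain O–H insertion product faster than it is trapped, or the trapping may proceed with poor syn or facial selectivity. The fallback builds the same C7–C8 bond and both stereocentres by known auxiliary chemistry, sets out from 1 and returns to the route at 6, bypassing 5. Williamson etherification of 1 with bromoacetic acid (NaOH, H2O, reflux, then HCl) should give 2-(4-bromo-2,6-dimethoxyphenoxy)acetic acid F1. Coupling with (S)-4-benzyloxazolidin-2-one (PivCl, Et3N, LiCl, THF, −20 °C to rt) should give (S)-4-benzyl-3-[2-(4-bromo-2,6-dimethoxyphenoxy)acetyl]oxazolidin-2-one F2. An Evans boron aldol reaction with 3 (Bu2BOTf, iPr2NEt, CH2Cl2, −78 to 0 °C; H2O2 work-up) should give the syn adduct (S)-4-benzyl-3-[(2S,3R)-2-(4-bromo-2,6-dimethoxyphenoxy)-3-hydroxy-3-(3,4,5-trimethoxyphenyl)propanoyl]oxazolidin-2-one F3, through a Z-boron enolate in a chair transition state whose face is dictated by the benzyl group. Reductive removal of the auxiliary (LiBH4, THF, 1 equiv H2O, 0 °C) should deliver diol 6.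

Step 4. The C7 alkoxide may displace the neighbouring sulfonate (oxetane closure, then unselective ring opening), or hydride may attack the aryl bromide on prolonged exposure. The fallback removes the free hydroxyl from the hydride step, sets out from 7 and returns at 11. Silylation (TBSOTf, 2,6-lutidine, CH2Cl2, −78 to 0 °C) should give (2R,3R)-2-(4-bromo-2,6-dimethoxyphenoxy)-3-(tert-butyldimethylsilyloxy)-3-(3,4,5-trimethoxyphenyl)propyl 4-methylbenzenesulfonate F4. LiBHEt3 (THF, 0 °C) should then give tert-butyl{[(1R,2R)-2-(4-bromo-2,6-dimethoxyphenoxy)-1-(3,4,5-trimethoxyphenyl)propyl]oxy}dimethylsilane F5. Suzuki–Miyaura coupling with 9 under the conditions of step 5 should give the bis(tert-butyldimethylsilyl) ether of 11 F6, and TBAF (2.5 equiv, THF) should remove both silyl groups to give 11.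

Step 3. Sulfonyl transfer may lose site selectivity, with reaction at both hydroxyls or ionisation of a benzylic sulfonate on the electron-rich ring A. The fallback replaces sulfonyl activation by oxyphosphonium activation, which is more sensitive to steric hindrance; it sets out from 6 and returns at 8. Iodine, PPh3 and imidazole (CH2Cl2, 0 °C, Appel-type) should convert only the primary hydroxyl and give (1R,2S)-2-(4-bromo-2,6-dimethoxyphenoxy)-3-iodo-1-(3,4,5-trimethoxyphenyl)propan-1-ol F7. LiBHEt3 (THF, 0 °C) should displace the iodide and deliver 8.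

Further compounds
F1 | step 1 | 2-(4-bromo-2,6-dimethoxyphenoxy)acetic acid | OC(=O)COc1c(OC)cc(Br)cc1OC
F2 | step 1 | (S)-4-benzyl-3-[2-(4-bromo-2,6-dimethoxyphenoxy)acetyl]oxazolidin-2-one | O=C(COc1c(OC)cc(Br)cc1OC)N1[C@@H](Cc2ccccc2)COC1=O
F3 | step 1 | (S)-4-benzyl-3-[(2S,3R)-2-(4-bromo-2,6-dimethoxyphenoxy)-3-hydroxy-3-(3,4,5-trimethoxyphenyl)propanoyl]oxazolidin-2-one | O=C([C@@H](Oc1c(OC)cc(Br)cc1OC)[C@H](O)c1cc(OC)c(OC)c(OC)c1)N1[C@@H](Cc2ccccc2)COC1=O
F4 | step 4 | (2R,3R)-2-(4-bromo-2,6-dimethoxyphenoxy)-3-(tert-butyldimethylsilyloxy)-3-(3,4,5-trimethoxyphenyl)propyl 4-methylbenzenesulfonate | Cc1ccc(cc1)S(=O)(=O)OC[C@@H](Oc1c(OC)cc(Br)cc1OC)[C@H](O[Si](C)(C)C(C)(C)C)c1cc(OC)c(OC)c(OC)c1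
F5 | step 4 | tert-butyl{[(1R,2R)-2-(4-bromo-2,6-dimethoxyphenoxy)-1-(3,4,5-trimethoxyphenyl)propyl]oxy}dimethylsilane | C[C@@H](Oc1c(OC)cc(Br)cc1OC)[C@H](O[Si](C)(C)C(C)(C)C)c1cc(OC)c(OC)c(OC)c1
F6 | step 4 | bis(tert-butyldimethylsilyl) ether of 11 (C7 hydroxyl and allylic hydroxyl both silylated, 7R,8R, E) | C[C@@H](Oc1c(OC)cc(/C=C/CO[Si](C)(C)C(C)(C)C)cc1OC)[C@H](O[Si](C)(C)C(C)(C)C)c1cc(OC)c(OC)c(OC)c1
F7 | step 3 | (1R,2S)-2-(4-bromo-2,6-dimethoxyphenoxy)-3-iodo-1-(3,4,5-trimethoxyphenyl)propan-1-ol | IC[C@@H](Oc1c(OC)cc(Br)cc1OC)[C@H](O)c1cc(OC)c(OC)c(OC)c1
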